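The target is C2-symmetric, so both chromans are cut at C4–C4a and O1–C8a, which removes both A rings. Ring A carries its C7 hydroxyl para to C4a and O1 on the adjacent C8a. This is the imprint of a p-quinol with C4a as carbinol carbon, C8a as enone β-carbon and C7 as carbonyl. In one flask the bis-Grignard reagent of an open-chain (R,R)-dibromide adds to p-benzoquinone monoketal (C4–C4a). Aqueous acid then unmasks dienone and side-chain alcohols, closes both pyran rings by oxa-Michael addition (O1–C8a), aromatises by loss of water and removes all silyl groups. The C3 centres stem from a catalytic double desymmetrisation of a bis(3-aryloxetane).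

Key step: step 7

Remark on the chemistry: both C3 centres read as R from the SMILES. Chroman numbering (O1, C2, C3, C4, C4a, C5 to C8, C8a; primes for ring B) is used throughout. The hand of the squaramide catalyst in step 5 is taken as the one that delivers R.

Step 1
Reactants: 1 (4-bromo-3-methoxyphenol); 2 (1-bromo-4-iodo-2-methoxybenzene)
Product: 3 bis(4-bromo-3-methoxyphenyl) ether
Conditions: CuI (10 mol %), picolinic acid (20 mol %), K3PO4, DMSO, 80 °C
Reagents that add atoms: none
Why: Ullmann-type diaryl ether synthesis in which the C–I bond of 2 should react well before the hindered, electron-rich C–Br bonds, so both bromides para to the new ether oxygen are kept as handles.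

Step 2
Reactants: 3 (bis(4-bromo-3-methoxyphenyl) ether); 4 (3-bromooxetane, two equivalents)
Product: 5 bis[3-methoxy-4-(oxetan-3-yl)phenyl] ether
Conditions: NiCl2(dme) (10 mol % per C–Br), 4,4'-di-tert-butyl-2,2'-bipyridine, NaI (cat.), Mn powder, DMA, 60 °C
Reagents that add atoms: none
Why: Nickel-catalysed reductive cross-electrophile coupling of an aryl bromide with a secondary alkyl bromide, for which 3-bromooxetane is an established partner, places the prochiral three-carbon unit (C2, C3, C4) on C1' of both equivalent rings.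

Step 3
Reactants: 5 (bis[3-methoxy-4-(oxetan-3-yl)phenyl] ether)
Product: 8 bis-phenol 6,6'-oxybis[2-methoxy-3-(oxetan-3-yl)phenol], via dilithiated diaryl ether 6 (not isolated), via bis(dimethyl boronate) 7 (not isolated)
Conditions: n-BuLi, TMEDA, THF, −20 → 0 °C; B(OMe)3, −78 °C → rt; 30 % aq H2O2, 0 °C → rt
Reagents that add atoms: hydrogen peroxide, OO
Why: Directed ortho-metalation takes the C3' hydrogen that lies between the methoxy and the bridging ether oxygen (cooperative 1,3-directors, as in the known 2,2'-dilithiation of diphenyl ethers), borylation and oxidative 1,2-migration turn it into the phenol, and oxetanes survive alkyllithiums when no Lewis acid is present.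

Step 4
Reactants: 8 (6,6'-oxybis[2-methoxy-3-(oxetan-3-yl)phenol])
Product: 9 bis{2-[(tert-butyldimethylsilyl)oxy]-3-methoxy-4-(oxetan-3-yl)phenyl} ether
Conditions: TBSCl, imidazole, DMF, 40 °C
Reagents that add atoms: tert-butyldimethylsilyl chloride, CC(C)(C)[Si](C)(C)Cl
Why: Imidazole-promoted silyl ether formation masks both C3' phenols with a group that tolerates TMSBr at low temperature and Grignard reagents and that aqueous acid removes at the end.

Step 5
Reactants: 9 (bis-silyl bis-oxetane)
Product: 11 (R,R)-bis(bromohydrin) (2R,2'R)-2,2'-{oxybis[3-(tert-butyldimethylsilyloxy)-2-methoxy-4,1-phenylene]}bis(3-bromopropan-1-ol), via bis(trimethylsilyl ether) 10 (not isolated)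
Conditions: TMSBr, chiral squaramide hydrogen-bond-donor catalyst (5 mol % per oxetane), t-BuOMe, −80 °C; then aq citric acid, THF, 0 °C
Reagents that add atoms: bromotrimethylsilane, C[Si](C)(C)Br
Why: Catalytic enantioselective desymmetrising ring opening of 3-aryloxetanes, in which the squaramide-bound bromide attacks one of the two enantiotopic CH2–O carbons of the silyl-activated oxetane by SN2, sets both C3 centres as R under catalyst control, and the two independent events should raise the enantiopurity of the (R,R) isomer (Horeau principle) while the meso isomer is removed by chromatography.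

Step 6
Reactants: 11 ((R,R)-bis(bromohydrin))
Product: 12 (R,R)-dibromide tetrakis(silyl ether), bis{4-[(2R)-1-bromo-3-(tert-butyldimethylsilyloxy)propan-2-yl]-2-(tert-butyldimethylsilyloxy)-3-methoxyphenyl} ether
Conditions: TBSCl, imidazole, CH2Cl2, 0 °C → rt
Reagents that add atoms: tert-butyldimethylsilyl chloride, CC(C)(C)[Si](C)(C)Cl
Why: Standard silylation, as routinely done on 3-bromopropanols, masks the primary hydroxyls against the Grignard reagent, and the weak base does not close the bromohydrin back to the achiral oxetane, so C3 stays R.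

Step 7
Reactants: 12 ((R,R)-dibromide tetrakis(silyl ether)); 13 (p-benzoquinone monoketal, 4,4-dimethoxycyclohexa-2,5-dien-1-one, two equivalents)
Product: 18 target bis-isoflavan (3R)-3-{3-hydroxy-4-[2-hydroxy-4-((3R)-7-hydroxychroman-3-yl)-3-methoxyphenoxy]-2-methoxyphenyl}chroman-7-ol, via bis-Grignard reagent 14 (not isolated), via bis(quinol ketal) 15 (not isolated), via bis(p-quinol) diol 16 (not isolated), via bis(oxa-Michael adduct) 17 (not isolated)
Conditions: Mg turnings, LiCl, THF, 25 °C; 13, THF, −78 → −20 °C; then 3 M aq HCl into the same flask, argon, 23 → 55 °C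
Reagents that add atoms: water, O
Why: Each primary alkylmagnesium arm of 14 adds 1,2 to the single carbonyl group of 13 (C4–C4a, the established route to p-quinol ketals), and the acid then hydrolyses the ketal (water delivers the later C7 oxygen) and the primary silyl ethers to give p-quinol 16. The free C2 hydroxyl adds to the dienone β-carbon C8a (O1–C8a) in a reversible 6-exo-trig oxa-Michael closure of each pyran ring (ring C), as known for p-quinols and cyclohexadienones that carry a hydroxyalkyl chain. Adduct 17 enolises to an arene hydrate that loses the C4a hydroxyl and the C8a hydrogen as water, the known acid dehydration of 4-hydroxycyclohexenones to phenols, and this irreversible aromatisation of ring A drains the Michael equilibrium while the same acid removes the aryl silyl ethers. Regiochemistry is built into 13: carbon can enter only at the carbonyl carbon, oxygen only at a β-carbon next to it, the two β-carbons give the same arene, and the ketal carbon para to C4a ends as C7–OH. The centres formed at C4a and C8a are transient and vanish on aromatisation, so no permanent stereocentre is made, and C3 (R, from step 5) has no acidifying or ionisable neighbour and is carried through unchanged. The step needs carbonyl rather than conjugate addition (uncatalysed Grignard reagent at low temperature) and ring closure ahead of the dienone–phenol shift or attack by ring B (an intramolecular oxygen nucleophile in dilute aqueous acid secures this).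

Compound list
1 | 4-bromo-3-methoxyphenol | COc1cc(O)ccc1Br | starting material
2 | 1-bromo-4-iodo-2-methoxybenzene | COc1cc(I)ccc1Br | starting material
3 | bis(4-bromo-3-methoxyphenyl) ether | COc1cc(Oc2ccc(Br)c(OC)c2)ccc1Br | intermediate
4 | 3-bromooxetane | BrC1COC1 | starting material
5 | bis[3-methoxy-4-(oxetan-3-yl)phenyl] ether | COc1cc(Oc2ccc(C3COC3)c(OC)c2)ccc1C1COC1 | intermediate
6 | dilithiated diaryl ether (Li on C3' of both rings, between OMe and the bridging oxygen) | COc1c([Li])c(Oc2ccc(C3COC3)c(OC)c2[Li])ccc1C1COC1 | intermediate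
7 | bis(dimethyl boronate) at C3' of both rings | COc1c(B(OC)OC)c(Oc2ccc(C3COC3)c(OC)c2B(OC)OC)ccc1C1COC1 | intermediate
8 | 6,6'-oxybis[2-methoxy-3-(oxetan-3-yl)phenol] | COc1c(O)c(Oc2ccc(C3COC3)c(OC)c2O)ccc1C1COC1 | intermediate
9 | bis{2-[(tert-butyldimethylsilyl)oxy]-3-methoxy-4-(oxetan-3-yl)phenyl} ether | COc1c(O[Si](C)(C)C(C)(C)C)c(Oc2ccc(C3COC3)c(OC)c2O[Si](C)(C)C(C)(C)C)ccc1C1COC1 | intermediate
10 | (R,R)-bis(3-bromo-1-trimethylsilyloxypropan-2-yl) compound, aryl TBS ethers in place | COc1c([C@@H](CBr)CO[Si](C)(C)C)ccc(Oc2ccc([C@@H](CBr)CO[Si](C)(C)C)c(OC)c2O[Si](C)(C)C(C)(C)C)c1O[Si](C)(C)C(C)(C)C | intermediate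
11 | (R,R)-bis(bromohydrin), aryl TBS ethers in place | COc1c([C@@H](CBr)CO)ccc(Oc2ccc([C@@H](CBr)CO)c(OC)c2O[Si](C)(C)C(C)(C)C)c1O[Si](C)(C)C(C)(C)C | intermediate
12 | (R,R)-dibromide tetrakis(TBS ether) | COc1c([C@@H](CBr)CO[Si](C)(C)C(C)(C)C)ccc(Oc2ccc([C@@H](CBr)CO[Si](C)(C)C(C)(C)C)c(OC)c2O[Si](C)(C)C(C)(C)C)c1O[Si](C)(C)C(C)(C)C | intermediate
13 | 4,4-dimethoxycyclohexa-2,5-dien-1-one (p-benzoquinone monoketal) | COC1(OC)C=CC(=O)C=C1 | starting material
14 | (R,R)-bis-Grignard reagent | COc1c([C@@H](C[Mg]Br)CO[Si](C)(C)C(C)(C)C)ccc(Oc2ccc([C@@H](C[Mg]Br)CO[Si](C)(C)C(C)(C)C)c(OC)c2O[Si](C)(C)C(C)(C)C)c1O[Si](C)(C)C(C)(C)C | intermediate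
15 | (R,R)-bis(quinol ketal), drawn as the free tertiary alcohols | COc1c([C@@H](CC2(O)C=CC(OC)(OC)C=C2)CO[Si](C)(C)C(C)(C)C)ccc(Oc2ccc([C@@H](CC3(O)C=CC(OC)(OC)C=C3)CO[Si](C)(C)C(C)(C)C)c(OC)c2O[Si](C)(C)C(C)(C)C)c1O[Si](C)(C)C(C)(C)C | intermediate
16 | (R,R)-bis(p-quinol) diol with free primary alcohols | COc1c([C@@H](CC2(O)C=CC(=O)C=C2)CO)ccc(Oc2ccc([C@@H](CC3(O)C=CC(=O)C=C3)CO)c(OC)c2O[Si](C)(C)C(C)(C)C)c1O[Si](C)(C)C(C)(C)C | intermediate
17 | bis(oxa-Michael adduct), two 4a-hydroxy-2,3,4,4a,8,8a-hexahydrochromen-7-one units, C3 is R, C4a and C8a are transient and unassigned | COc1c([C@@H]2COC3CC(=O)C=CC3(O)C2)ccc(Oc2ccc([C@@H]3COC4CC(=O)C=CC4(O)C3)c(OC)c2O[Si](C)(C)C(C)(C)C)c1O[Si](C)(C)C(C)(C)C | intermediate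
18 | CNP0116832.1, (3R,3R)-bis-isoflavan diaryl ether | COc1c([C@@H]2COc3cc(O)ccc3C2)ccc(Oc2ccc([C@@H]3COc4cc(O)ccc4C3)c(OC)c2O)c1O | target

Total step count: 7. Longest linear sequence: 7 (steps 1 to 7).

Steps most likely to fail

Step 7.
- What may go wrong: magnesium insertion may stall on one arm. Part of the reagent may add in conjugate fashion. The quinol may suffer alkyl migration or attack by ring B before the pyran closes. The hindered aryl silyl ethers may leave only slowly.
- Fallback: it replaces the dearomatised ring A synthon by two cross-couplings. It sets out from 12 and comes back at 18.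
- 12 is treated with Zn dust and LiCl in THF to give the bis(alkylzinc bromide) F1.
- F1 undergoes Negishi coupling (Pd(OAc)2, SPhos, THF, 25 °C) at the C–I bond of (3-bromo-4-iodophenoxy)(tert-butyl)dimethylsilane F2, itself made from commercial 3-bromo-4-iodophenol with TBSCl and imidazole. This gives the bis(2-bromobenzyl) hexasilyl ether F3.
- Camphorsulfonic acid in MeOH–CH2Cl2 at 0 °C frees only the primary alcohols and gives the dibromo diol F4.
- A double intramolecular C–O coupling (Pd(OAc)2, 2-(di-tert-butylphosphino)-1,1'-binaphthyl, Cs2CO3, toluene, 70 °C) closes both pyran rings to the tetrasilyl bis-chroman F5.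
- TBAF buffered by AcOH in THF then gives 18.

Step 5.
- What may go wrong: the ortho-methoxy group and the size of the substrate may weaken the discrimination of the enantiotopic C–O bonds. An uncatalysed background opening may erode it further.
- Fallback: it moves the stereochemical decision to an enzyme. It sets out from 9 and comes back at 11.
- Acetolysis of both oxetanes (Ac2O, Sc(OTf)3 cat., CH2Cl2, 0 °C) gives the prochiral tetraacetate F6.
- Lipase-catalysed hydrolysis of one enantiotopic acetate per arm (pH 7 buffer, cosolvent) gives the (S,S)-bis(monoacetate) F7.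
- Appel bromination (CBr4, PPh3, CH2Cl2) of the free hydroxyls gives the (R,R)-bis(bromo acetate) F8.
- DIBAL-H in CH2Cl2 at −78 °C removes the acetates without base and gives 11.

Step 2.
- What may go wrong: oxidative addition to the electron-rich, ortho-substituted aryl bromide may be slow. Hydrodehalogenation, homocoupling of either partner or coupling on one ring only may then take over.
- Fallback: it builds the oxetane on the arene instead of coupling it. It sets out from 3 and comes back at 5.
- Double palladium-catalysed α-arylation of diethyl malonate (Pd(OAc)2, P(t-Bu)3·HBF4, K3PO4, toluene, 100 °C) gives the bis(arylmalonate) F9.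
- LiAlH4 in THF at 0 °C gives the tetraol F10.
- Treatment in one flask with n-BuLi, TsCl and again n-BuLi (THF, 0 → 60 °C) passes through the bis(monotosylate) F11, which closes by intramolecular Williamson etherification to 5.

Further compounds
F1 | step 7 | (R,R)-bis(alkylzinc bromide) | COc1c([C@@H](C[Zn]Br)CO[Si](C)(C)C(C)(C)C)ccc(Oc2ccc([C@@H](C[Zn]Br)CO[Si](C)(C)C(C)(C)C)c(OC)c2O[Si](C)(C)C(C)(C)C)c1O[Si](C)(C)C(C)(C)C
F2 | step 7 | (3-bromo-4-iodophenoxy)(tert-butyl)dimethylsilane | CC(C)(C)[Si](C)(C)Oc1ccc(I)c(Br)c1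
F3 | step 7 | (R,R)-bis(2-bromobenzyl) hexasilyl ether | COc1c([C@@H](Cc2ccc(O[Si](C)(C)C(C)(C)C)cc2Br)CO[Si](C)(C)C(C)(C)C)ccc(Oc2ccc([C@@H](Cc3ccc(O[Si](C)(C)C(C)(C)C)cc3Br)CO[Si](C)(C)C(C)(C)C)c(OC)c2O[Si](C)(C)C(C)(C)C)c1O[Si](C)(C)C(C)(C)C
F4 | step 7 | (R,R)-dibromo diol, aryl silyl ethers in place | COc1c([C@@H](Cc2ccc(O[Si](C)(C)C(C)(C)C)cc2Br)CO)ccc(Oc2ccc([C@@H](Cc3ccc(O[Si](C)(C)C(C)(C)C)cc3Br)CO)c(OC)c2O[Si](C)(C)C(C)(C)C)c1O[Si](C)(C)C(C)(C)C
F5 | step 7 | (3R,3R)-tetrasilyl bis-chroman | COc1c([C@@H]2COc3cc(O[Si](C)(C)C(C)(C)C)ccc3C2)ccc(Oc2ccc([C@@H]3COc4cc(O[Si](C)(C)C(C)(C)C)ccc4C3)c(OC)c2O[Si](C)(C)C(C)(C)C)c1O[Si](C)(C)C(C)(C)C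
F6 | step 5 | prochiral tetraacetate | COc1c(C(COC(C)=O)COC(C)=O)ccc(Oc2ccc(C(COC(C)=O)COC(C)=O)c(OC)c2O[Si](C)(C)C(C)(C)C)c1O[Si](C)(C)C(C)(C)C
F7 | step 5 | (S,S)-bis(monoacetate) | COc1c([C@@H](CO)COC(C)=O)ccc(Oc2ccc([C@@H](CO)COC(C)=O)c(OC)c2O[Si](C)(C)C(C)(C)C)c1O[Si](C)(C)C(C)(C)C
F8 | step 5 | (R,R)-bis(bromo acetate) | COc1c([C@@H](CBr)COC(C)=O)ccc(Oc2ccc([C@@H](CBr)COC(C)=O)c(OC)c2O[Si](C)(C)C(C)(C)C)c1O[Si](C)(C)C(C)(C)C
F9 | step 2 | tetraethyl bis(arylmalonate) | COc1cc(Oc2ccc(C(C(=O)OCC)C(=O)OCC)c(OC)c2)ccc1C(C(=O)OCC)C(=O)OCC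
F10 | step 2 | bis(2-arylpropane-1,3-diol) tetraol | COc1cc(Oc2ccc(C(CO)CO)c(OC)c2)ccc1C(CO)CO
F11 | step 2 | bis(monotosylate), configuration not controlled | COc1cc(Oc2ccc(C(CO)COS(=O)(=O)c3ccc(C)cc3)c(OC)c2)ccc1C(CO)COS(=O)(=O)c1ccc(C)cc1
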